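**Retrosynthetic overview**
- The only ring, the butenolide, is formed last by closing the lactone C5–O1 bond; this C–O bond formation also creates the single stereocentre (C5, R).
- The species that closes is an achiral, O-protonated 3-aryl-2-oxopent-3-enoic acid (a hydroxy-pentadienyl cation) paired with a chiral N-triflylphosphoramide anion.
- That cation is generated in the same flask from 4-hydroxyphenylpyruvic acid and an aryl ethyl enol ether (acid-mediated C4–C5 union, then loss of ethanol). C5 carries OEt and never OH, so closure by acyl substitution is excluded.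
- The enol ether comes from Suzuki–Miyaura coupling of 4-bromo-2-prenylphenol with an (E)-2-ethoxyvinyl boronate; the bromophenol comes from ortho-C-prenylation of 4-bromophenol.
- No protecting groups; three steps.

The facial sense of the new ring closure cannot be predicted, so the catalyst enantiomer that gives the (R)-lactone is the one used; the first run shows which that is.

**Step 1**
Reactants: 1 4-bromophenol; 2 1-bromo-3-methylbut-2-ene (prenyl bromide)
Product: 3 4-bromo-2-(3-methylbut-2-en-1-yl)phenol
Conditions: NaH (1.05 equiv), toluene, 0 °C; then 2 (1.0 equiv), 0 °C → rt, 16 h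
Reagents that add atoms: none
Why: The sodium phenoxide, a tight ion pair in a non-polar solvent, is alkylated at the ortho carbon (para is blocked by Br) by the primary allylic bromide and the dienone tautomerises back to the phenol (ortho-selective phenoxide C-alkylation).

**Step 2**
Reactants: 3 4-bromo-2-(3-methylbut-2-en-1-yl)phenol; 4 (E)-2-(2-ethoxyvinyl)-4,4,5,5-tetramethyl-1,3,2-dioxaborolane
Product: 5 (E)-4-(2-ethoxyvinyl)-2-(3-methylbut-2-en-1-yl)phenol
Conditions: Pd(dppf)Cl2 (3 mol%), K3PO4 (3 equiv), 1,4-dioxane/H2O 4:1, 80 °C, 6 h; chromatography on Et3N-deactivated silica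
Reagents that add atoms: none
Why: Suzuki–Miyaura coupling of an aryl bromide with an alkenyl boronate proceeds with retention of the E geometry, and the free phenol, the trisubstituted prenyl alkene and the base-stable enol ether are untouched.

**Step 3**
Reactants: 5 (E)-4-(2-ethoxyvinyl)-2-(3-methylbut-2-en-1-yl)phenol; 6 3-(4-hydroxyphenyl)-2-oxopropanoic acid (4-hydroxyphenylpyruvic acid)
Product: 9 (R)-3-hydroxy-4-(4-hydroxyphenyl)-5-[4-hydroxy-3-(3-methylbut-2-en-1-yl)benzyl]furan-2(5H)-one, via ethoxy keto acid 7 (not isolated), via enone acid 8 (not isolated)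
Conditions: 6 (1.0 equiv), 5 (1.3 equiv, added over 6 h), 3,3'-bis(2,4,6-triisopropylphenyl)-1,1'-binaphthyl-2,2'-diyl N-triflylphosphoramide (5 mol%, the enantiomer that leads to the (R)-lactone), 5 Å molecular sieves, CH2Cl2/t-BuOMe 3:1, −30 → −10 °C; Et3N quench
Reagents that add atoms: none
Why: Proposed new method: the chiral acid protonates enol ether 5 to an oxocarbenium ion that is attacked by the enol carbon of 6 (C4–C5 bond, its stereochemistry is irrelevant); the enol form of adduct 7 is a vinylogous acetal that loses ethanol to give O-protonated 8, a hydroxy-pentadienyl cation ion-paired with the chiral phosphoramide anion; the carboxyl C=O oxygen then closes onto C5 in a conrotatory 4π (oxa-Nazarov-type, formally 5-endo oxa-Michael) ring closure whose face is chosen by the anion, so C5–O1 bond formation makes the ring and the (R) centre in one event, and every E/Z or tautomeric form of 8 re-enters through the same cation; the closest known reactions are chiral N-triflylphosphoramide-catalysed Nazarov cyclisations and additions to β,γ-unsaturated α-keto esters, Brønsted-acid-catalysed aldol-type additions of enols to vinyl ethers, and acid-promoted cyclisation of α'-hydroxy enones to furan-3(2H)-ones.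

**Compound list**
1 | 4-bromophenol | Oc1ccc(Br)cc1 | starting material
2 | 1-bromo-3-methylbut-2-ene (prenyl bromide) | CC(C)=CCBr | starting material
3 | 4-bromo-2-(3-methylbut-2-en-1-yl)phenol | CC(C)=CCc1cc(Br)ccc1O | intermediate
4 | (E)-2-(2-ethoxyvinyl)-4,4,5,5-tetramethyl-1,3,2-dioxaborolane | CCO/C=C/B1OC(C)(C)C(C)(C)O1 | starting material
5 | (E)-4-(2-ethoxyvinyl)-2-(3-methylbut-2-en-1-yl)phenol | CCO/C=C/c1ccc(O)c(CC=C(C)C)c1 | intermediate
6 | 3-(4-hydroxyphenyl)-2-oxopropanoic acid (4-hydroxyphenylpyruvic acid) | O=C(O)C(=O)Cc1ccc(O)cc1 | starting material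
7 | 4-ethoxy-3-(4-hydroxyphenyl)-5-[4-hydroxy-3-(3-methylbut-2-en-1-yl)phenyl]-2-oxopentanoic acid (stereoisomer mixture, formed in the flask) | CCOC(Cc1ccc(O)c(CC=C(C)C)c1)C(c1ccc(O)cc1)C(=O)C(=O)O | intermediate
8 | 3-(4-hydroxyphenyl)-5-[4-hydroxy-3-(3-methylbut-2-en-1-yl)phenyl]-2-oxopent-3-enoic acid (E/Z, achiral; its O-protonated form is the cation that closes) | O=C(O)C(=O)C(=CCc1ccc(O)c(CC=C(C)C)c1)c1ccc(O)cc1 | intermediate
9 | (R)-3-hydroxy-4-(4-hydroxyphenyl)-5-[4-hydroxy-3-(3-methylbut-2-en-1-yl)benzyl]furan-2(5H)-one | CC(C)=CCc1cc(C[C@H]2OC(=O)C(O)=C2c2ccc(O)cc2)ccc1O | target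

**Totals**
Total step count: 3. Longest linear sequence: 3 steps (1 → 3 → 5 → 9).

**Steps most likely to fail**

Step 3 (the proposed new step) is the most likely to fail.
- Risks: a racemic background reaction catalysed by acid 6 itself; oligomerisation of 5; acid-induced chroman formation from the ortho-prenylphenol; a six-membered lactone from protonation of the styrene tautomer of 8; an unknown or low sense of induction; slow re-ionisation of 9 that would erode ee.
- Fallback, known chemistry only, setting out from 5 and 6 and returning at 9: 5 is hydrolysed with dilute aqueous HCl in THF at 0 °C to 2-[4-hydroxy-3-(3-methylbut-2-en-1-yl)phenyl]acetaldehyde F5. Acid 6 is esterified with methanol and catalytic acid to methyl 3-(4-hydroxyphenyl)-2-oxopropanoate F6. The two are joined by the established amine-base aldol addition–lactonisation (DBU, DMF, 0 °C) to racemic 3-hydroxy-4-(4-hydroxyphenyl)-5-[4-hydroxy-3-(3-methylbut-2-en-1-yl)benzyl]furan-2(5H)-one F7. Preparative chromatography on a chiral stationary phase then gives 9 and sets aside its (S)-enantiomer F8. Here the ring closes by acyl substitution and the stereocentre comes from resolution.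

Step 1 is the next most likely to fail.
- Risks: O-prenylation, 2,6-diprenylation and chroman formation lower the yield of the direct C-alkylation.
- Fallback, setting out from 1 and returning at 3: 1 is O-allylated (allyl bromide, K2CO3, acetone, reflux) to allyl 4-bromophenyl ether F1. Aromatic Claisen rearrangement (neat, 200 °C) gives 2-allyl-4-bromophenol F2. Cross-metathesis with excess 2-methyl-2-butene (second-generation Grubbs catalyst, (H2IMes)(PCy3)Cl2Ru=CHPh, CH2Cl2, 40 °C) converts the allyl group into the prenyl group of 3.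

Step 2 is the least likely of the three to fail.
- Risks: slow oxidative addition into the electron-rich bromophenoxide, protodeboronation of 4, and hydrolysis of the enol ether on work-up.
- Fallback, setting out from 3 and returning at 5: 3 is treated with n-BuLi (2.2 equiv, THF, −78 °C) and then DMF to give 4-hydroxy-3-(3-methylbut-2-en-1-yl)benzaldehyde F3. Wittig reaction with (ethoxymethyl)triphenylphosphonium chloride and KOt-Bu (THF, 0 °C) gives 5 together with (Z)-4-(2-ethoxyvinyl)-2-(3-methylbut-2-en-1-yl)phenol F4. The mixture is used as such in step 3, because both isomers give the same oxocarbenium ion.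

**Further compounds**
F1 | step 1 | allyl 4-bromophenyl ether (1-bromo-4-(prop-2-en-1-yloxy)benzene) | C=CCOc1ccc(Br)cc1
F2 | step 1 | 2-allyl-4-bromophenol | C=CCc1cc(Br)ccc1O
F3 | step 2 | 4-hydroxy-3-(3-methylbut-2-en-1-yl)benzaldehyde | CC(C)=CCc1cc(C=O)ccc1O
F4 | step 2 | (Z)-4-(2-ethoxyvinyl)-2-(3-methylbut-2-en-1-yl)phenol | CCO/C=C\c1ccc(O)c(CC=C(C)C)c1
F5 | step 3 | 2-[4-hydroxy-3-(3-methylbut-2-en-1-yl)phenyl]acetaldehyde | CC(C)=CCc1cc(CC=O)ccc1O
F6 | step 3 | methyl 3-(4-hydroxyphenyl)-2-oxopropanoate | COC(=O)C(=O)Cc1ccc(O)cc1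
F7 | step 3 | racemic 3-hydroxy-4-(4-hydroxyphenyl)-5-[4-hydroxy-3-(3-methylbut-2-en-1-yl)benzyl]furan-2(5H)-one | CC(C)=CCc1cc(CC2OC(=O)C(O)=C2c2ccc(O)cc2)ccc1O
F8 | step 3 | (S)-3-hydroxy-4-(4-hydroxyphenyl)-5-[4-hydroxy-3-(3-methylbut-2-en-1-yl)benzyl]furan-2(5H)-one | CC(C)=CCc1cc(C[C@@H]2OC(=O)C(O)=C2c2ccc(O)cc2)ccc1O
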